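**Retrosynthetic overview**

1. Target 16 is two (5S,7S,10S)-7,10-epoxyicetexane (brussonol) units joined by a cis-fused 1,4-benzodioxane, O12–C14′ and O11–C13′ (icetexane locants; primes mark the ene-1,2-dione unit, whose six-membered ring C′ is C8′, C9′, C11′–C14′).
2. The dioxane is not closed as a six-membered ring: it comes from the seven-membered benzodioxepine hemiketal in which O11 sits on the C12′ carbonyl, by a 1,2-shift of O11 to the fully substituted C13′ (ring contraction, C12′=O restored). Enabling feature: in ring C′ the O12-bearing C14′ and the C12′ ketone are 1,3-related with C13′ between them, and a catechol spans two 1,3-diaxial sites, so O11 is held over C12′=O anti to a leaving group on C13′.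
3. The same operation joins the two C20 halves: the 12-phenoxide of 9 opens the C13′/C14′ cyclic sulfate 12 at C14′, which places O12 and leaves the sulfate on C13′ as that leaving group.
4. Both halves come from one compound, 11-O-MOM-brussonol 9: it is the nucleophile as such, and the electrophile after dearomatisation to o-quinone monoketal 10, cis-dihydroxylation (11) and cyclic sulfate formation (12).
5. 9 comes from (+)-carnosic acid 1 (rings A and C from the chiral pool): O-differentiation, ring B enlarged from six to seven members by 1,2-aryl shift (6), oxygen bridge through p-quinone methide 8. Order of rings: B, tetrahydrofuran bridge, then cyclic sulfate and benzodioxepine (both transient), dioxane last.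

Key step: step 11

Assumption: the hindered, hydrogen-bonded 11-OH of carnosic acid is alkylated only after the 12-OH and the acid; this differentiates the two catechol oxygens for the whole route.

Step 1
Reactants: 1 (+)-carnosic acid
Product: 2 benzyl 12-O-benzylcarnosate
Conditions: BnBr (2.2 equiv), K2CO3, DMF, 0 °C to rt, Ar
Reagents that add atoms: benzyl bromide BrCc1ccccc1
Why: Williamson O-alkylation of the carboxylate and of the more accessible 12-phenoxide, while the 11-OH, flanked by C1H2 and C20 and hydrogen-bonded to C20=O, should stay free; no stereocentre is touched.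

Step 2
Reactants: 2 benzyl 12-O-benzylcarnosate
Product: 3 benzyl 12-O-benzyl-11-O-(methoxymethyl)carnosate
Conditions: NaH, MOMCl, DMF, 0 °C
Reagents that add atoms: chloromethyl methyl ether COCCl
Why: Williamson-type alkylation of the hindered 11-phenoxide by the small, very reactive chloromethyl ether installs the acetal that later decides which oxygen ends on C14′.

Step 3
Reactants: 3 benzyl 12-O-benzyl-11-O-(methoxymethyl)carnosate
Product: 4 12-benzyloxy-11-(methoxymethoxy)abieta-8,11,13-trien-20-ol
Conditions: LiAlH4, THF, 0 °C to reflux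
Reagents that add atoms: none
Why: LiAlH4 reduction of the neopentyl benzyl ester to the C20 primary alcohol; aryl ethers and the MOM acetal are inert to hydride.

Step 4
Reactants: 4 12-benzyloxy-11-(methoxymethoxy)abieta-8,11,13-trien-20-ol
Product: 5 12-benzyloxy-11-(methoxymethoxy)abieta-8,11,13-trien-20-yl methanesulfonate
Conditions: MsCl, Et3N, CH2Cl2, 0 °C
Reagents that add atoms: methanesulfonyl chloride CS(=O)(=O)Cl
Why: Sulfonylation of the only free hydroxyl (through sulfene) gives the leaving group for the ring expansion.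

Step 5
Reactants: 5 12-benzyloxy-11-(methoxymethoxy)abieta-8,11,13-trien-20-yl methanesulfonate
Product: 6 (5S,10S)-12-benzyloxy-11-(methoxymethoxy)icetexa-8,11,13-trien-10-ol
Conditions: NaHCO3, H2O–1,4-dioxane (1:1), 90 °C
Reagents that add atoms: water O
Why: Solvolytic Wagner–Meerwein ring expansion (neophyl-type 1,2-shift of the electron-rich aryl carbon C9 from C10 to C20) turns six-membered ring B into the seven-membered icetexane ring, and water should add axially to the C10 cation anti to H5, setting the 10-hydroxyl trans to H5.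

Step 6
Reactants: 6 (5S,10S)-12-benzyloxy-11-(methoxymethoxy)icetexa-8,11,13-trien-10-ol
Product: 7 (5S,10S)-11-(methoxymethoxy)icetexa-8,11,13-triene-10,12-diol
Conditions: H2 (1 atm), Pd/C, EtOAc, rt
Reagents that add atoms: none
Why: Hydrogenolysis of the benzyl aryl ether frees the 12-phenol; MOM ether, tertiary alcohol and arene are untouched.

Step 7
Reactants: 7 (5S,10S)-11-(methoxymethoxy)icetexa-8,11,13-triene-10,12-diol
Product: 9 11-O-(methoxymethyl)brussonol, via p-quinone methide 8 (not isolated)
Conditions: Ag2O, CH2Cl2, rt; then Et3N (cat.)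
Reagents that add atoms: none
Why: Ag2O oxidises the 2,6-disubstituted p-alkylphenol to p-quinone methide 8, and 5-exo-trig oxa-1,6-addition of the C10 hydroxyl to C7 rearomatises the ring; C7 is set by the tether, since the hydroxyl can reach only one face of the methide carbon.

Step 8
Reactants: 9 11-O-(methoxymethyl)brussonol
Product: 10 (5S,7S,10S)-7,10-epoxy-11-methoxy-11-(methoxymethoxy)icetexa-8,13-dien-12-one
Conditions: PhI(OAc)2, MeOH, 0 °C
Reagents that add atoms: methanol CO
Why: Oxidative dearomatisation of a 2-alkoxyphenol to an o-quinone monoketal (masked o-benzoquinone): methanol should capture the MOM-bearing C11 faster than the MOM group can leave, giving a ring that cannot rearomatise; C11 forms as an inconsequential mixture of epimers.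

Step 9
Reactants: 10 (5S,7S,10S)-7,10-epoxy-11-methoxy-11-(methoxymethoxy)icetexa-8,13-dien-12-one
Product: 11 (5S,7S,10S,13S,14S)-7,10-epoxy-13,14-dihydroxy-11-methoxy-11-(methoxymethoxy)icetex-8-en-12-one
Conditions: OsO4 (5 mol %), NMO, citric acid, t-BuOH–H2O, rt
Reagents that add atoms: N-methylmorpholine N-oxide C[N+]1([O-])CCOCC1; water O
Why: Upjohn cis-dihydroxylation: only the trisubstituted C13=C14 bond is accessible (C8=C9 is tetrasubstituted and buried), and OsO4 should add suprafacially from the face of the one-atom oxygen bridge, away from the two-carbon C5–C6 bridge, which sets both carbinol centres cis on that face.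

Step 10
Reactants: 11 (5S,7S,10S,13S,14S)-7,10-epoxy-13,14-dihydroxy-11-methoxy-11-(methoxymethoxy)icetex-8-en-12-one
Product: 12 13,14-cyclic sulfate of 11
Conditions: SO2Im2, DBU (cat.), CH2Cl2, 0 °C to rt
Reagents that add atoms: 1,1′-sulfonyldiimidazole O=S(=O)(n1ccnc1)n1ccnc1
Why: Double O-sulfonylation of the cis-1,2-diol closes the five-membered cyclic sulfate without forming a free alkoxide (no retro-aldol); both C–O bonds are kept, so the configuration from step 9 is carried over.

Step 11
Reactants: 9 11-O-(methoxymethyl)brussonol; 12 13,14-cyclic sulfate of 11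
Product: 16 CNP0371333.1 (target), via potassium sulfate monoester 13 (not isolated), via phenol dione hydrogen sulfate 14 (not isolated), via benzodioxepine hemiketal 15 (not isolated)
Conditions: KN(SiMe3)2, 18-crown-6, THF, 0 °C; 12, 0 to 40 °C; then TFA–H2O (9:1), 0 °C to rt
Reagents that add atoms: none
Why: Proposed new method: the phenoxide of 9 opens cyclic sulfate 12 by SN2 at the secondary, allylic C14′ with inversion (trans-diaxial opening, as in double displacements at cyclic sulfates), so that 13 carries O12 axial on one face and the tertiary C13′ sulfate axial on the other; aqueous acid then removes both MOM groups, which frees the 11-phenol and collapses the C11′ ketal to the ketone (14). The phenol, held 1,3-diaxial to C12′ by the O12–C14′ ether, adds to the now 1,2-dicarbonyl C12′ (7-exo-trig) to give the seven-membered benzodioxepine hemiketal 15, and electron push from the hemiketal hydroxyl drives a 1,2-shift of O11 from C12′ to C13′ with loss of hydrogen sulfate, which contracts the seven-membered ring to the six-membered 1,4-dioxane and restores C12′=O. The closest known reaction types are the semipinacol rearrangement of 2-sulfonyloxy alcohols, the 1,2-migration of an anomeric aryloxy or alkoxy group to C2 when a trans-2-hydroxyl of a glycoside is activated, and the epoxy ether to α-alkoxy ketone rearrangement. The dioxane is thus closed by migration through a three-membered oxonium-like transition state (3-exo-tet at C13′) and not by direct attack, which the tertiary, neopentyl-like C13′ should not allow. C14′ is set by inversion of the diol centre of step 9 (S to R) and C13′ by inversion in the shift (S to R), O11 being delivered on the face of O12 by the tether, so the ring fusion must be cis. The step needs O11 rather than the acyl carbon C11′ to migrate, substitution rather than elimination, and O12 rather than O11 on C14′: the trans-diaxial O11/sulfate alignment fixed by the cyclic sulfate opening secures the first, H14′ being syn to the sulfate the second, and the MOM group that blocks O11 of 9 until after the union the third.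

**Compound list**

1 | (+)-carnosic acid, (4aR,10aS) | CC(C)c1cc2c(c(O)c1O)[C@@]1(C(=O)O)CCCC(C)(C)[C@@H]1CC2 | starting material
2 | benzyl 12-O-benzylcarnosate | CC(C)c1cc2c(c(O)c1OCc1ccccc1)[C@@]1(C(=O)OCc3ccccc3)CCCC(C)(C)[C@@H]1CC2 | intermediate
3 | benzyl 12-O-benzyl-11-O-(methoxymethyl)carnosate | CC(C)c1cc2c(c(OCOC)c1OCc1ccccc1)[C@@]1(C(=O)OCc3ccccc3)CCCC(C)(C)[C@@H]1CC2 | intermediate
4 | (5S,10R)-12-benzyloxy-11-(methoxymethoxy)abieta-8,11,13-trien-20-ol | CC(C)c1cc2c(c(OCOC)c1OCc1ccccc1)[C@@]1(CO)CCCC(C)(C)[C@@H]1CC2 | intermediate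
5 | 20-methanesulfonate of 4 | CC(C)c1cc2c(c(OCOC)c1OCc1ccccc1)[C@@]1(COS(C)(=O)=O)CCCC(C)(C)[C@@H]1CC2 | intermediate
6 | (5S,10S)-12-benzyloxy-11-(methoxymethoxy)icetexa-8,11,13-trien-10-ol (10-OH trans to H5) | CC(C)c1cc2c(c(OCOC)c1OCc1ccccc1)C[C@@]1(O)CCCC(C)(C)[C@@H]1CC2 | intermediate
7 | (5S,10S)-11-(methoxymethoxy)icetexa-8,11,13-triene-10,12-diol | CC(C)c1cc2c(c(OCOC)c1O)C[C@@]1(O)CCCC(C)(C)[C@@H]1CC2 | intermediate
8 | (5S,10S)-10-hydroxy-11-(methoxymethoxy)icetexa-7,9(11),13-trien-12-one (p-quinone methide) | CC(C)C1=CC2=CC[C@H]3C(C)(C)CCC[C@]3(O)CC2=C(OCOC)C1=O | intermediate (not isolated)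
9 | 11-O-(methoxymethyl)brussonol, (5S,7S,10S)-7,10-epoxy-11-(methoxymethoxy)icetexa-8,11,13-trien-12-ol | CC(C)c1cc2c(c(OCOC)c1O)C[C@@]13CCCC(C)(C)[C@@H]1C[C@@H]2O3 | intermediate
10 | (5S,7S,10S)-7,10-epoxy-11-methoxy-11-(methoxymethoxy)icetexa-8,13-dien-12-one (o-quinone monoketal, both C11 epimers) | CC(C)C1=CC2=C(C[C@@]34CCCC(C)(C)[C@@H]3C[C@@H]2O4)C(OC)(OCOC)C1=O | intermediate
11 | (5S,7S,10S,13S,14S)-7,10-epoxy-13,14-dihydroxy-11-methoxy-11-(methoxymethoxy)icetex-8-en-12-one (cis-diol on the oxygen-bridge face) | O=C1[C@](O)(C(C)C)[C@@H](O)C2=C(C[C@@]34CCCC(C)(C)[C@@H]3C[C@@H]2O4)C1(OC)OCOC | intermediate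
12 | 13,14-cyclic sulfate of 11, (13S,14S) | O=C1[C@@]2(C(C)C)OS(=O)(=O)O[C@H]2C2=C(C[C@@]34CCCC(C)(C)[C@@H]3C[C@@H]2O4)C1(OC)OCOC | intermediate
13 | potassium (13′S,14′R)-14′-aryloxy 13′-sulfate (aryl = 9 through O12; O12 and sulfate trans) | CC(C)c1cc2c(c(OCOC)c1O[C@@H]1C3=C(C[C@@]45CCCC(C)(C)[C@@H]4C[C@@H]3O5)C(OC)(OCOC)C(=O)[C@]1(OS(=O)(=O)[O-])C(C)C)C[C@@]13CCCC(C)(C)[C@@H]1C[C@@H]2O3.[K+] | intermediate (not isolated)
14 | free 11-phenol, 11′,12′-dione, 13′-hydrogen sulfate | CC(C)c1cc2c(c(O)c1O[C@@H]1C3=C(C[C@@]45CCCC(C)(C)[C@@H]4C[C@@H]3O5)C(=O)C(=O)[C@]1(OS(=O)(=O)O)C(C)C)C[C@@]13CCCC(C)(C)[C@@H]1C[C@@H]2O3 | intermediate (not isolated)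
15 | seven-membered benzodioxepine hemiketal (O11 on C12′, O12 on C14′, hydrogen sulfate on C13′) | CC(C)c1cc2c(c3c1O[C@@H]1C4=C(C[C@@]56CCCC(C)(C)[C@@H]5C[C@@H]4O6)C(=O)[C@](O)(O3)[C@]1(OS(=O)(=O)O)C(C)C)C[C@@]13CCCC(C)(C)[C@@H]1C[C@@H]2O3 | intermediate (not isolated)
16 | CNP0371333.1, (13′R,14′R) cis-fused dimer | CC(C)c1cc2c(c3c1O[C@@H]1C4=C(C[C@@]56CCCC(C)(C)[C@@H]5C[C@@H]4O6)C(=O)C(=O)[C@]1(C(C)C)O3)C[C@@]13CCCC(C)(C)[C@@H]1C[C@@H]2O3 | target

**Step count and risks**

Total steps: 11. Longest linear sequence: 11 steps (1 to 16; compound 9 serves both halves, in steps 8 and 11).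

Steps most likely to fail:

Step 11 (proposed new method). The SN2 opening must take place on the more shielded face of ring C′ next to a fully substituted carbon and may be slow. In the acid stage, hydrolysis or elimination of the tertiary sulfate, or a 1,2-acyl shift, may outrun the migration of O11.

Step 9. Osmylation of the hindered, electron-poor enone may be slow, or face selectivity between the oxygen-bridge face and the C5–C6 bridge face may be poor. Fallback, setting out from 10: Weitz–Scheffer epoxidation (t-BuOOH, DBU, CH2Cl2) gives the α,β-epoxy ketone F1 by conjugate attack of the small peroxide at C14. The potassium phenoxide of 9 (KN(SiMe3)2, 18-crown-6, THF) opens F1 at C14′ with inversion to the trans-hydroxy ether F2. SO3·pyridine in DMF followed by K2CO3 turns the tertiary hydroxyl into the sulfate, which is 13; the route is rejoined there at the acid stage of step 11.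

Step 5. The C10 cation may be lost to elimination or to capture by the neighbouring 11-oxygen instead of water, or water may add without face preference. Fallback, setting out from 5: rearrangement without water (2,6-lutidine, toluene, 100 °C) to the ring-expanded 1(10)-alkene F3, then Mukaiyama hydration [Mn(dpm)3 (cat.), PhSiH3, O2, i-PrOH, 0 °C], which places the hydroxyl on the more substituted C10 by hydrogen-atom transfer and oxygen capture. This returns to the route at 6.

Further compounds
F1 | step 9 | (13S,14S)-13,14-epoxide of 10 (epoxide on the oxygen-bridge face) | O=C1[C@@]2(C(C)C)O[C@H]2C2=C(C[C@@]34CCCC(C)(C)[C@@H]3C[C@@H]2O4)C1(OC)OCOC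
F2 | step 9 | (13′S,14′R)-14′-aryloxy-13′-hydroxy ketone (aryl = 9 through O12) | CC(C)c1cc2c(c(OCOC)c1O[C@@H]1C3=C(C[C@@]45CCCC(C)(C)[C@@H]4C[C@@H]3O5)C(OC)(OCOC)C(=O)[C@]1(O)C(C)C)C[C@@]13CCCC(C)(C)[C@@H]1C[C@@H]2O3
F3 | step 5 | (5S)-12-benzyloxy-11-(methoxymethoxy)icetexa-1(10),8,11,13-tetraene | CC(C)c1cc2c(c(OCOC)c1OCc1ccccc1)CC1=CCCC(C)(C)[C@@H]1CC2
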